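**Plan**
1. Retrosynthesis: the C–CO2H bond of the acrylic acid is cut first (back to a terminal alkyne on C2), then the O1–C6 bond of the 3,6-dihydro-2H-pyran (O1, stereocentre C2, C3, C4=C5 with the chain on C5, C6).
2. Enabling feature: the allylic ether O1–C6–C5=C4 of the six-membered ring is the 1,3-transposed form of a four-membered ring with O1 on C4 and an exocyclic C5=C6 methylene, i.e. a 2-alkynyl-4-alkenyl oxetane.
3. Further cuts: O1–C2 of the oxetane (Williamson closure), C3–C4 (aldol of a silyl ynone with an enal), and the CH2–CH2 bond joining a farnesyl unit to a methallyl unit.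
4. Forward order: the chain is joined first (farnesyl bromide with methallyl alcohol dianion, oxidation, aldol), then the oxetane closes, then the pyran arises by copper-catalysed ring expansion, and last the alkyne is unmasked and hydrocarboxylated.
5. Stereochemistry: C2 comes from a catalyst-controlled transfer hydrogenation of the ynone (3S carbinol) and is inverted to R in the oxetane closure. The allylic oxygen is silylated beforehand so that only the propargylic oxygen can become the leaving group; a closure in the other sense would retain C2 and erode the enantiomeric purity. The E-alkenes are bought with farnesyl bromide.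

Key step: step 9

Remark: the carbinol centre that ends as C4 of the oxetane is made and carried as both epimers (RS, drawn without configuration), because it becomes sp2 in step 9.

**Step 1**
Reactants: 1 (2E,6E)-farnesyl bromide; 2 methallyl alcohol
Product: 4 (5E,9E)-6,10,14-trimethyl-2-methylidenepentadeca-5,9,13-trien-1-ol, via dilithiated methallyl alcohol 3 (not isolated)
Conditions: 2, n-BuLi (2.1 equiv), TMEDA, Et2O, 0 °C to rt; then 1, −78 °C to rt; H2O quench
Reagents that add atoms: none
Why: The allyl/alkoxide dianion formed with n-BuLi/TMEDA is alkylated at carbon by the primary allylic bromide (dianion C-alkylation, SN2), which should join the C19 chain without touching the E-alkenes.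

**Step 2**
Reactants: 4 (5E,9E)-6,10,14-trimethyl-2-methylidenepentadeca-5,9,13-trien-1-ol
Product: 5 (5E,9E)-6,10,14-trimethyl-2-methylidenepentadeca-5,9,13-trienal
Conditions: activated MnO2 (excess), CH2Cl2, rt
Reagents that add atoms: none
Why: MnO2 oxidises allylic alcohols selectively to enals under neutral conditions (allylic alcohol oxidation), so the isolated trisubstituted alkenes should stay untouched.

**Step 3**
Reactants: 5 (5E,9E)-6,10,14-trimethyl-2-methylidenepentadeca-5,9,13-trienal; 6 4-(triisopropylsilyl)but-3-yn-2-one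
Product: 8 (5RS,9E,13E)-5-hydroxy-10,14,18-trimethyl-6-methylidene-1-(triisopropylsilyl)nonadeca-9,13,17-trien-1-yn-3-one, via ynone lithium enolate 7 (not isolated)
Conditions: 6, LiN(i-Pr)2 (LDA, 1.2 equiv), THF, −78 °C; then 5, −78 °C; AcOH quench at −78 °C
Reagents that add atoms: none
Why: The kinetic lithium enolate of the methyl ynone adds 1,2 to the non-enolisable enal at −78 °C (aldol addition), the TIPS group shielding the ynone β-carbon from conjugate addition, and the new carbinol centre is deliberately formed without control because it is erased in step 9.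

**Step 4**
Reactants: 8 (5RS,9E,13E)-5-hydroxy-10,14,18-trimethyl-6-methylidene-1-(triisopropylsilyl)nonadeca-9,13,17-trien-1-yn-3-one
Product: 9 (5RS,9E,13E)-10,14,18-trimethyl-6-methylidene-5-[(triethylsilyl)oxy]-1-(triisopropylsilyl)nonadeca-9,13,17-trien-1-yn-3-one
Conditions: TESOTf, 2,6-lutidine, CH2Cl2, −78 °C
Reagents that add atoms: triethylsilyl trifluoromethanesulfonate, CC[Si](CC)(CC)OS(=O)(=O)C(F)(F)F
Why: Silylation with a silyl triflate and a hindered, non-nucleophilic base at low temperature (silyl ether formation) should cap the allylic hydroxyl without β-elimination or conjugate addition to the ynone, so that later only the propargylic oxygen can be activated.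

**Step 5**
Reactants: 9 (5RS,9E,13E)-10,14,18-trimethyl-6-methylidene-5-[(triethylsilyl)oxy]-1-(triisopropylsilyl)nonadeca-9,13,17-trien-1-yn-3-one
Product: 10 (3S,5RS,9E,13E)-10,14,18-trimethyl-6-methylidene-5-[(triethylsilyl)oxy]-1-(triisopropylsilyl)nonadeca-9,13,17-trien-1-yn-3-ol
Conditions: Ru[(S,S)-TsNCH(Ph)CH(Ph)NH](p-cymene) (3 mol%), i-PrOH, rt
Reagents that add atoms: none
Why: Noyori asymmetric transfer hydrogenation of a silyl ynone, in which the (S,S)-ligand dictates the carbonyl face that receives hydride (the alkynyl group being recognised as the unsaturated substituent), should give the 3S carbinol under catalyst control regardless of the neighbouring silyloxy centre, the base-free amido complex sparing the β-silyloxy ketone.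

**Step 6**
Reactants: 10 (3S,5RS,9E,13E)-10,14,18-trimethyl-6-methylidene-5-[(triethylsilyl)oxy]-1-(triisopropylsilyl)nonadeca-9,13,17-trien-1-yn-3-ol
Product: 11 (3S,5RS,9E,13E)-10,14,18-trimethyl-6-methylidene-5-[(triethylsilyl)oxy]-1-(triisopropylsilyl)nonadeca-9,13,17-trien-1-yn-3-yl methanesulfonate
Conditions: MsCl, Et3N, CH2Cl2, −20 to 0 °C
Reagents that add atoms: methanesulfonyl chloride, CS(=O)(=O)Cl
Why: Sulfonylation of a secondary propargylic alcohol takes place at oxygen with retention (mesylate formation) and should give a configurationally stable SN2 electrophile.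

**Step 7**
Reactants: 11 (3S,5RS,9E,13E)-10,14,18-trimethyl-6-methylidene-5-[(triethylsilyl)oxy]-1-(triisopropylsilyl)nonadeca-9,13,17-trien-1-yn-3-yl methanesulfonate
Product: 12 (3S,5RS,9E,13E)-5-hydroxy-10,14,18-trimethyl-6-methylidene-1-(triisopropylsilyl)nonadeca-9,13,17-trien-1-yn-3-yl methanesulfonate
Conditions: HF·pyridine, pyridine, THF, 0 °C
Reagents that add atoms: none
Why: Buffered HF·pyridine cleaves the triethylsilyl ether (fluoride-mediated O-desilylation) much faster than the alkynyl–TIPS bond and should neither displace the mesylate nor protonate the polyene.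

**Step 8**
Reactants: 12 (3S,5RS,9E,13E)-5-hydroxy-10,14,18-trimethyl-6-methylidene-1-(triisopropylsilyl)nonadeca-9,13,17-trien-1-yn-3-yl methanesulfonate
Product: 14 (2R,4RS)-2-[(triisopropylsilyl)ethynyl]-4-[(5E,9E)-6,10,14-trimethylpentadeca-1,5,9,13-tetraen-2-yl]oxetane, via sodium alkoxide of 12 13 (not isolated)
Conditions: NaH, THF, 0 °C to rt
Reagents that add atoms: none
Why: In this intramolecular Williamson etherification the allylic alkoxide displaces the propargylic mesylate in a 4-exo-tet SN2 closure with inversion, so 3S should become 2R at the oxetane carbon, and since only the allylic oxygen is free no retentive pathway can compete.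

**Step 9**
Reactants: 14 (2R,4RS)-2-[(triisopropylsilyl)ethynyl]-4-[(5E,9E)-6,10,14-trimethylpentadeca-1,5,9,13-tetraen-2-yl]oxetane
Product: 15 (2R)-2-[(triisopropylsilyl)ethynyl]-5-[(3E,7E)-4,8,12-trimethyltrideca-3,7,11-trien-1-yl]-3,6-dihydro-2H-pyran
Conditions: Cu(OTf)2 (5 mol%), CH2Cl2, −20 °C to rt
Reagents that add atoms: none
Why: Cu(OTf)2 binds the oxetane oxygen and ring strain drives heterolysis of the allylic C4–O1 bond to a contact ion pair of a 2-alkyl allyl cation and a copper alkoxide, which recombines at the CH2 terminus C6 in a net 1,3-oxygen shift. The closest known reaction is the Lewis- or Brønsted-acid-catalysed ring expansion of 2-vinyl oxetanes to 3,6-dihydro-2H-pyrans. The six-membered ring closes by O1–C6 bond formation, 6-endo with respect to the allyl unit (SN2'-type), leaving the C4=C5 alkene in the ring with the chain on C5. No stereocentre is created: C2 is a spectator and keeps its R configuration, and C4 becomes sp2, so both epimers of 14 should give the same product. The step needs ionisation of the allylic rather than the propargylic C–O bond and oxygen recapture faster than attack by the chain alkenes; the better stabilised allyl cation, the tethered alkoxide (only the ion pair with C6 syn to oxygen can collapse, the other returns to the oxetane) and the low temperature should secure this. The TIPS group keeps the alkyne away from copper.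

**Step 10**
Reactants: 15 (2R)-2-[(triisopropylsilyl)ethynyl]-5-[(3E,7E)-4,8,12-trimethyltrideca-3,7,11-trien-1-yl]-3,6-dihydro-2H-pyran
Product: 16 (2R)-2-ethynyl-5-[(3E,7E)-4,8,12-trimethyltrideca-3,7,11-trien-1-yl]-3,6-dihydro-2H-pyran
Conditions: Bu4NF, THF, 0 °C to rt
Reagents that add atoms: none
Why: Fluoride cleaves the C(sp)–Si bond (protodesilylation of a silyl alkyne) while the ethers, the alkenes and the stereocentre should be inert.

**Step 11**
Reactants: 16 (2R)-2-ethynyl-5-[(3E,7E)-4,8,12-trimethyltrideca-3,7,11-trien-1-yl]-3,6-dihydro-2H-pyran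
Product: 17 2-{(2R)-5-[(3E,7E)-4,8,12-trimethyltrideca-3,7,11-trien-1-yl]-3,6-dihydro-2H-pyran-2-yl}prop-2-enoic acid (CNP0171598.2)
Conditions: Pd(OAc)2 (5 mol%), Xantphos (10 mol%), HCO2H (2 equiv), Ac2O (20 mol%), toluene, 80 °C
Reagents that add atoms: formic acid, OC=O
Why: In this palladium-catalysed Markovnikov hydrocarboxylation of a terminal alkyne, with formic acid as the source of CO and water, insertion into the palladium hydride places the metal on the internal carbon and CO insertion then gives the α-methylene acid, the alkyne reacting far faster than the trisubstituted alkenes and the adjacent stereocentre not being involved.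

**Compound list**
1 | (2E,6E)-farnesyl bromide | CC(C)=CCC/C(C)=C/CC/C(C)=C/CBr | starting material
2 | methallyl alcohol (2-methylprop-2-en-1-ol) | CC(=C)CO | starting material
3 | dilithiated methallyl alcohol [lithium 2-(lithiomethyl)prop-2-en-1-olate], not isolated | [Li]CC(=C)CO[Li] | intermediate
4 | (5E,9E)-6,10,14-trimethyl-2-methylidenepentadeca-5,9,13-trien-1-ol | C=C(CO)CC/C=C(\C)CC/C=C(\C)CCC=C(C)C | intermediate
5 | (5E,9E)-6,10,14-trimethyl-2-methylidenepentadeca-5,9,13-trienal | C=C(C=O)CC/C=C(\C)CC/C=C(\C)CCC=C(C)C | intermediate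
6 | 4-(triisopropylsilyl)but-3-yn-2-one | CC(=O)C#C[Si](C(C)C)(C(C)C)C(C)C | starting material
7 | lithium 4-(triisopropylsilyl)but-1-en-3-yn-2-olate (ynone lithium enolate), not isolated | C=C(O[Li])C#C[Si](C(C)C)(C(C)C)C(C)C | intermediate
8 | (5RS,9E,13E)-5-hydroxy-10,14,18-trimethyl-6-methylidene-1-(triisopropylsilyl)nonadeca-9,13,17-trien-1-yn-3-one | CC(C)[Si](C#CC(=O)CC(O)C(=C)CC/C=C(\C)CC/C=C(\C)CCC=C(C)C)(C(C)C)C(C)C | intermediate
9 | (5RS,9E,13E)-10,14,18-trimethyl-6-methylidene-5-[(triethylsilyl)oxy]-1-(triisopropylsilyl)nonadeca-9,13,17-trien-1-yn-3-one | CC(C)[Si](C#CC(=O)CC(O[Si](CC)(CC)CC)C(=C)CC/C=C(\C)CC/C=C(\C)CCC=C(C)C)(C(C)C)C(C)C | intermediate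
10 | (3S,5RS,9E,13E)-10,14,18-trimethyl-6-methylidene-5-[(triethylsilyl)oxy]-1-(triisopropylsilyl)nonadeca-9,13,17-trien-1-yn-3-ol | CC(C)[Si](C#C[C@@H](O)CC(O[Si](CC)(CC)CC)C(=C)CC/C=C(\C)CC/C=C(\C)CCC=C(C)C)(C(C)C)C(C)C | intermediate
11 | (3S,5RS,9E,13E)-10,14,18-trimethyl-6-methylidene-5-[(triethylsilyl)oxy]-1-(triisopropylsilyl)nonadeca-9,13,17-trien-1-yn-3-yl methanesulfonate | CC(C)[Si](C#C[C@@H](OS(C)(=O)=O)CC(O[Si](CC)(CC)CC)C(=C)CC/C=C(\C)CC/C=C(\C)CCC=C(C)C)(C(C)C)C(C)C | intermediate
12 | (3S,5RS,9E,13E)-5-hydroxy-10,14,18-trimethyl-6-methylidene-1-(triisopropylsilyl)nonadeca-9,13,17-trien-1-yn-3-yl methanesulfonate | CC(C)[Si](C#C[C@@H](OS(C)(=O)=O)CC(O)C(=C)CC/C=C(\C)CC/C=C(\C)CCC=C(C)C)(C(C)C)C(C)C | intermediate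
13 | sodium alkoxide of 12, not isolated | CC(C)[Si](C#C[C@@H](OS(C)(=O)=O)CC(O[Na])C(=C)CC/C=C(\C)CC/C=C(\C)CCC=C(C)C)(C(C)C)C(C)C | intermediate
14 | (2R,4RS)-2-[(triisopropylsilyl)ethynyl]-4-[(5E,9E)-6,10,14-trimethylpentadeca-1,5,9,13-tetraen-2-yl]oxetane | CC(C)[Si](C#C[C@H]1CC(O1)C(=C)CC/C=C(\C)CC/C=C(\C)CCC=C(C)C)(C(C)C)C(C)C | intermediate
15 | (2R)-2-[(triisopropylsilyl)ethynyl]-5-[(3E,7E)-4,8,12-trimethyltrideca-3,7,11-trien-1-yl]-3,6-dihydro-2H-pyran | CC(C)[Si](C#C[C@H]1CC=C(CC/C=C(\C)CC/C=C(\C)CCC=C(C)C)CO1)(C(C)C)C(C)C | intermediate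
16 | (2R)-2-ethynyl-5-[(3E,7E)-4,8,12-trimethyltrideca-3,7,11-trien-1-yl]-3,6-dihydro-2H-pyran | C#C[C@H]1CC=C(CC/C=C(\C)CC/C=C(\C)CCC=C(C)C)CO1 | intermediate
17 | 2-{(2R)-5-[(3E,7E)-4,8,12-trimethyltrideca-3,7,11-trien-1-yl]-3,6-dihydro-2H-pyran-2-yl}prop-2-enoic acid (CNP0171598.2) | C=C(C(=O)O)[C@H]1CC=C(CC/C=C(\C)CC/C=C(\C)CCC=C(C)C)CO1 | target

**Step count**
Total: 11 steps. Longest linear sequence: 11 steps (from 1 and 2 to 17); the purchased ynone 6 enters at step 3.

**Steps most likely to fail**

Step 9 (ring expansion). The propargylic C2–O1 bond may ionise instead of the allylic one, the allyl cation may be captured by the nearest trisubstituted chain alkene (cation–olefin cyclisation), or traces of triflic acid may oligomerise the polyene before oxygen recapture. The fallback builds the same ring by olefin metathesis; it sets out from 4 and returns at 15.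
- Appel bromination of 4 (CBr4, PPh3, CH2Cl2, 0 °C) should give (5E,9E)-2-(bromomethyl)-6,10,14-trimethylpentadeca-1,5,9,13-tetraene F1.
- Brown allylation of commercial 3-(triisopropylsilyl)prop-2-ynal with (+)-Ipc2B(allyl), the reagent derived from (−)-α-pinene (Et2O, −78 °C, then NaOH/H2O2), should give (3R)-1-(triisopropylsilyl)hex-5-en-1-yn-3-ol F2, by analogy with aryl aldehydes.
- Williamson etherification of F2 with F1 (NaH, THF/DMF, 0 °C) gives (3R)-3-{[(5E,9E)-6,10,14-trimethyl-2-methylidenepentadeca-5,9,13-trien-1-yl]oxy}-1-(triisopropylsilyl)hex-5-en-1-yne F3.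
- Ring-closing metathesis of F3 with the second-generation Grubbs catalyst RuCl2(H2IMes)(PCy3)(=CHPh) (CH2Cl2, 40 °C) joins the allyl CH to the 1,1-disubstituted alkene and should give 15. The hindered silyl alkyne and the trisubstituted chain alkenes are expected to stay out of the metathesis, and C2 then comes from the allylation with retention.

Step 8 (oxetane closure). Grob-type fragmentation of the γ-mesyloxy alkoxide (back to enal 5 and an enyne) or base-induced elimination toward the conjugated enyne may outrun the strained 4-exo-tet displacement. The fallback removes the alkoxide from the ring closure; it sets out from 10 and returns at 14.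
- Tf2O with 2,6-di-tert-butyl-4-methylpyridine (CH2Cl2, −78 °C) converts 10 into (3S,5RS,9E,13E)-10,14,18-trimethyl-6-methylidene-5-[(triethylsilyl)oxy]-1-(triisopropylsilyl)nonadeca-9,13,17-trien-1-yn-3-yl trifluoromethanesulfonate F4.
- On warming, the neighbouring silyl ether oxygen should displace the triflate with inversion, and the silyloxonium ion loses the silyl group to triflate. This gives 14 with the same 2R configuration in one operation and without any base-sensitive alkoxide.
- Ionisation of the propargylic triflate, and with it loss of configuration, is the risk of this fallback; it is kept down by low temperature.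

Step 11 (hydrocarboxylation). Hydropalladation may take the wrong regiochemistry (linear acid), the alkenylpalladium next to the ring oxygen may undergo β-alkoxide elimination, or the palladium hydride may migrate the ring and chain alkenes. The fallback installs the carboxyl carbon through a vinyl metal; it sets out from 16 and returns at 17.
- Hydrostannation of 16 (Bu3SnH, Mo(CO)3(CNtBu)3 cat., hydroquinone, THF, 55 °C) is α-selective for propargylic ethers and should give tributyl(1-{(2R)-5-[(3E,7E)-4,8,12-trimethyltrideca-3,7,11-trien-1-yl]-3,6-dihydro-2H-pyran-2-yl}ethenyl)stannane F5.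
- Tin–lithium exchange (n-BuLi, THF, −78 °C) gives (1-{(2R)-5-[(3E,7E)-4,8,12-trimethyltrideca-3,7,11-trien-1-yl]-3,6-dihydro-2H-pyran-2-yl}ethenyl)lithium F6.
- F6 is trapped with CO2 at −78 °C and acidified with dilute HCl to give 17.

**Further compounds**
F1 | step 9 | (5E,9E)-2-(bromomethyl)-6,10,14-trimethylpentadeca-1,5,9,13-tetraene | C=C(CBr)CC/C=C(\C)CC/C=C(\C)CCC=C(C)C
F2 | step 9 | (3R)-1-(triisopropylsilyl)hex-5-en-1-yn-3-ol | CC(C)[Si](C#C[C@H](O)CC=C)(C(C)C)C(C)C
F3 | step 9 | (3R)-3-{[(5E,9E)-6,10,14-trimethyl-2-methylidenepentadeca-5,9,13-trien-1-yl]oxy}-1-(triisopropylsilyl)hex-5-en-1-yne | CC(C)[Si](C#C[C@H](OCC(=C)CC/C=C(\C)CC/C=C(\C)CCC=C(C)C)CC=C)(C(C)C)C(C)C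
F4 | step 8 | (3S,5RS,9E,13E)-10,14,18-trimethyl-6-methylidene-5-[(triethylsilyl)oxy]-1-(triisopropylsilyl)nonadeca-9,13,17-trien-1-yn-3-yl trifluoromethanesulfonate | CC(C)[Si](C#C[C@@H](OS(=O)(=O)C(F)(F)F)CC(O[Si](CC)(CC)CC)C(=C)CC/C=C(\C)CC/C=C(\C)CCC=C(C)C)(C(C)C)C(C)C
F5 | step 11 | tributyl(1-{(2R)-5-[(3E,7E)-4,8,12-trimethyltrideca-3,7,11-trien-1-yl]-3,6-dihydro-2H-pyran-2-yl}ethenyl)stannane | C=C([Sn](CCCC)(CCCC)CCCC)[C@H]1CC=C(CC/C=C(\C)CC/C=C(\C)CCC=C(C)C)CO1
F6 | step 11 | (1-{(2R)-5-[(3E,7E)-4,8,12-trimethyltrideca-3,7,11-trien-1-yl]-3,6-dihydro-2H-pyran-2-yl}ethenyl)lithium | C=C([Li])[C@H]1CC=C(CC/C=C(\C)CC/C=C(\C)CCC=C(C)C)CO1
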